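## Retrosynthetic overview

1. Target ⇒ cleave the C19–O acyl bond: labda-13(16),14-diene-7α,8α,19-triol plus an O-silylated (Z)-p-coumaric acid; the ester is made late and the silyl group then removed.
2. Triol ⇒ C8–O and C7–O bonds: hydride opening (at C17) of a 7α-hydroxy-8α,17-epoxide, which comes from the exocyclic C8=C17 alkene by a one-pot Se/V allylic hydroxylation–directed epoxidation (new), both oxygens delivered to the α face.
3. 13(16),14-Diene ⇒ Pd(0) 1,4-elimination of an (E)-allylic acetate, placed after the oxidation and before the hydride step.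
4. No carbocycle is built: rings A/B with C4, C5, C9, C10 and the C19 oxygen are taken intact from (+)-isocupressic acid; the only ring formed is the transient spiro-oxirane.
5. (Z)-Acid ⇒ Ando Z-selective olefination of 4-silyloxybenzaldehyde.

Assumption: (+)-isocupressic acid (1), a catalogue labdane acid (the main diterpene acid of ponderosa pine needles), is accepted as the purchasable feedstock; it is a fine chemical, not a bulk one.

## Route

Step 1
Reactants: 1 (+)-isocupressic acid
Product: 2 15-O-acetylisocupressic acid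
Conditions: Ac2O (1.5 equiv), pyridine, DMAP (5 mol %), CH2Cl2, 0 °C → rt; aq. NaHCO3, then pH 3 work-up
Reagents that add atoms: acetic anhydride, CC(=O)OC(C)=O
Why: DMAP-catalysed O-acylation takes the only alcohol (primary, allylic), the hindered C19 acid at most forms a mixed anhydride that the aqueous work-up hydrolyses, and the acetate both deactivates C13=C14 toward the oxidants of step 2 and is the leaving group for step 3; no stereocentre is touched.

Step 2
Reactants: 2 15-O-acetylisocupressic acid
Product: 4 (13E)-15-acetoxy-8α,17-epoxy-7α-hydroxylabd-13-en-19-oic acid, via 7α-hydroxy allylic alcohol 3 (not isolated)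
Conditions: SeO2 (20 mol %), VO(acac)2 (5 mol %), t-BuOOH (5.5 M in decane, 3.5 equiv), 4 Å MS, CH2Cl2, 0 °C → rt
Reagents that add atoms: tert-butyl hydroperoxide, CC(C)(C)OO
Why: Proposed new method: a Se(IV)/V(V) relay oxidation in which the SeO2/t-BuOOH ene reaction at the exocyclic C8=C17 bond and the following [2,3]-shift deliver oxygen axially to C7 (7α, as in the Sharpless allylic hydroxylation), the resulting allylic alcohol 3 is captured at once as a vanadium(V) alkoxide whose tert-butylperoxo ligand transfers oxygen to the same (α) face of C8=C17 (as in the Sharpless–Michaelson directed epoxidation), so C7–O and C8–O are both set α in one operation and the alcohol is consumed before it can over-oxidise to the enone, while the C13=C14 bond is protected from both catalysts by its allylic acetate; the closest known chemistry is these two reactions run as separate steps and the singlet-oxygen/Ti(IV) hydroxy-epoxidation, which gives the transposed regioisomer.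

Step 3
Reactants: 4 (13E)-15-acetoxy-8α,17-epoxy-7α-hydroxylabd-13-en-19-oic acid
Product: 5 8α,17-epoxy-7α-hydroxylabda-13(16),14-dien-19-oic acid
Conditions: Pd(PPh3)4 (5 mol %), Et3N (3 equiv), THF, 65 °C; AgNO3–silica chromatography
Reagents that add atoms: none
Why: Tsuji–Trost ionisation of the (E)-allylic acetate gives a π-allylpalladium in which the C16 methyl is anti, and base-assisted loss of one of its hydrogens (Pd(0) 1,4-elimination) gives the 2-substituted butadiene, with the non-allylic epoxide, the 7-OH and the carboxylate as spectators; running it before the epoxide is opened avoids O-allylation by a C8 hydroxyl.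

Step 4
Reactants: 5 8α,17-epoxy-7α-hydroxylabda-13(16),14-dien-19-oic acid
Product: 6 labda-13(16),14-diene-7α,8α,19-triol
Conditions: LiAlH4 (6 equiv), THF, 0 °C → reflux; Fieser work-up
Reagents that add atoms: none
Why: LiAlH4 reduces the C19 acid to CH2OH and opens the spiro-oxirane by SN2 hydride attack at the unhindered CH2 terminus (C17), so the C8–O bond is untouched and C8 ends as 8α-OH/8β-CH3, cis to the 7α-OH; the diene is inert.

Step 5
Reactants: 7 4-(tert-butyldimethylsilyloxy)benzaldehyde; 8 ethyl (diphenoxyphosphoryl)acetate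
Product: 9 ethyl (Z)-3-[4-(tert-butyldimethylsilyloxy)phenyl]prop-2-enoate
Conditions: NaH (1.1 equiv), THF, −78 °C → −20 °C
Reagents that add atoms: none
Why: the Ando diaryl-phosphonoacetate Horner–Wadsworth–Emmons olefination is kinetically Z-selective for aryl aldehydes (expected Z:E about 9:1 or better).

Step 6
Reactants: 9 ethyl (Z)-3-[4-(tert-butyldimethylsilyloxy)phenyl]prop-2-enoate
Product: 10 (Z)-p-coumaric acid
Conditions: LiOH·H2O (5 equiv), THF/MeOH/H2O 3:1:1, rt, dark; 1 M HCl to pH 2; recrystallise
Reagents that add atoms: lithium hydroxide (its oxygen becomes the carboxyl OH), [Li+].[OH-]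
Why: saponification of the ethyl ester, in which hydroxide also cleaves the aryl silyl ether; the Z-alkene is stable to aqueous base in the dark and the minor E-acid is removed by crystallisation.

Step 7
Reactants: 10 (Z)-p-coumaric acid
Product: 12 (Z)-3-[4-(tert-butyldimethylsilyloxy)phenyl]prop-2-enoic acid, via bis-silyl cinnamate 11 (not isolated)
Conditions: TBSCl (2.4 equiv), imidazole (5 equiv), DMF, rt; then THF/AcOH/H2O 4:1:1, rt, dark
Reagents that add atoms: tert-butyldimethylsilyl chloride, CC(C)(C)[Si](C)(C)Cl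
Why: both acidic OH groups are silylated and the very labile silyl ester is then hydrolysed selectively by mild aqueous acid, leaving the aryl silyl ether (standard phenol protection of a hydroxycinnamic acid).

Step 8
Reactants: 6 labda-13(16),14-diene-7α,8α,19-triol; 12 (Z)-3-[4-(tert-butyldimethylsilyloxy)phenyl]prop-2-enoic acid (1.2 equiv)
Product: 13 7α,8α-dihydroxylabda-13(16),14-dien-19-yl (Z)-3-[4-(tert-butyldimethylsilyloxy)phenyl]prop-2-enoate
Conditions: EDC·HCl (1.5 equiv), DMAP (0.3 equiv), CH2Cl2, 0 °C → rt, dark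
Reagents that add atoms: none
Why: Steglich esterification acylates only the primary C19-OH (the axial 7α-OH is flanked by the quaternary C8 and the 8α-OH is tertiary), and carbodiimide/DMAP activation at 0 °C in the dark should keep the Z-geometry; no stereocentre is affected.

Step 9
Reactants: 13 7α,8α-dihydroxylabda-13(16),14-dien-19-yl (Z)-3-[4-(tert-butyldimethylsilyloxy)phenyl]prop-2-enoate
Product: 14 7α,8α-dihydroxylabda-13(16),14-dien-19-yl (Z)-3-(4-hydroxyphenyl)prop-2-enoate (target; 4S,5R,7R,8S,9R,10S)
Conditions: HF·pyridine, pyridine/THF, 0 °C, dark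
Reagents that add atoms: none
Why: fluoride desilylation of the aryl silyl ether under buffered, non-basic conditions leaves the Z-enoate, the diene and the cis-diol untouched.

## Compound list

1 | (+)-isocupressic acid, (13E)-15-hydroxylabda-8(17),13-dien-19-oic acid (4S,5R,9S,10R) | OC/C=C(\C)CC[C@H]1C(=C)CC[C@H]2[C@@](C)(C(=O)O)CCC[C@@]21C | starting material
2 | 15-O-acetylisocupressic acid | CC(=O)OC/C=C(\C)CC[C@H]1C(=C)CC[C@H]2[C@@](C)(C(=O)O)CCC[C@@]21C | intermediate
3 | (13E)-15-acetoxy-7α-hydroxylabda-8(17),13-dien-19-oic acid (7-OH axial, trans to C20) | CC(=O)OC/C=C(\C)CC[C@H]1C(=C)[C@H](O)C[C@H]2[C@@](C)(C(=O)O)CCC[C@@]21C | intermediate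
4 | (13E)-15-acetoxy-8α,17-epoxy-7α-hydroxylabd-13-en-19-oic acid (oxirane O and 7-OH both α) | CC(=O)OC/C=C(\C)CC[C@H]1[C@]3(OC3)[C@H](O)C[C@H]2[C@@](C)(C(=O)O)CCC[C@@]21C | intermediate
5 | 8α,17-epoxy-7α-hydroxylabda-13(16),14-dien-19-oic acid | C=CC(=C)CC[C@H]1[C@]3(OC3)[C@H](O)C[C@H]2[C@@](C)(C(=O)O)CCC[C@@]21C | intermediate
6 | labda-13(16),14-diene-7α,8α,19-triol | C=CC(=C)CC[C@H]1[C@](C)(O)[C@H](O)C[C@H]2[C@@](C)(CO)CCC[C@@]21C | intermediate
7 | 4-(tert-butyldimethylsilyloxy)benzaldehyde | O=Cc1ccc(O[Si](C)(C)C(C)(C)C)cc1 | starting material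
8 | ethyl (diphenoxyphosphoryl)acetate | CCOC(=O)CP(=O)(Oc1ccccc1)Oc1ccccc1 | starting material
9 | ethyl (Z)-3-[4-(tert-butyldimethylsilyloxy)phenyl]prop-2-enoate | CCOC(=O)/C=C\c1ccc(O[Si](C)(C)C(C)(C)C)cc1 | intermediate
10 | (Z)-p-coumaric acid | OC(=O)/C=C\c1ccc(O)cc1 | intermediate
11 | tert-butyldimethylsilyl (Z)-3-[4-(tert-butyldimethylsilyloxy)phenyl]prop-2-enoate | CC(C)(C)[Si](C)(C)OC(=O)/C=C\c1ccc(O[Si](C)(C)C(C)(C)C)cc1 | intermediate
12 | (Z)-3-[4-(tert-butyldimethylsilyloxy)phenyl]prop-2-enoic acid | OC(=O)/C=C\c1ccc(O[Si](C)(C)C(C)(C)C)cc1 | intermediate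
13 | 7α,8α-dihydroxylabda-13(16),14-dien-19-yl (Z)-3-[4-(tert-butyldimethylsilyloxy)phenyl]prop-2-enoate | C=CC(=C)CC[C@H]1[C@](C)(O)[C@H](O)C[C@H]2[C@@](C)(COC(=O)/C=C\c3ccc(O[Si](C)(C)C(C)(C)C)cc3)CCC[C@@]21C | intermediate
14 | 7α,8α-dihydroxylabda-13(16),14-dien-19-yl (Z)-3-(4-hydroxyphenyl)prop-2-enoate | C=CC(=C)CC[C@H]1[C@](C)(O)[C@H](O)C[C@H]2[C@@](C)(COC(=O)/C=C\c3ccc(O)cc3)CCC[C@@]21C | target

## Step count and risk

Total step count: 9 (steps 1–4 on the terpenoid, steps 5–7 for the acid, steps 8–9 coupling and deprotection).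
Longest linear sequence: 6 steps (1, 2, 3, 4, 8, 9).

Three steps most likely to fail:

- **Step 2 (the proposed relay oxidation).** The two catalysts may interfere, the acid-labile spiro-oxirane may not survive selenous acid, or the 7-enone may form. The fallback sets out from 2 and comes back at 4. The relay is given up and the two oxidations are run as separate, isolated literature reactions. SeO2 (0.5 equiv)/t-BuOOH in CH2Cl2 at rt gives the allylic alcohol 3, which is now purified. A separate VO(acac)2 (3 mol %)/t-BuOOH epoxidation in toluene at 0 °C then gives 4. No compound outside the list is made (none F0).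

- **Step 3 (Pd 1,4-elimination).** Hydrogen may be lost from C12 instead of C16, giving 12,14-dienes, or the π-allyl may be trapped by oxygen nucleophiles. The fallback sets out from 4 and comes back at 6; it fixes the diene position through a ketone instead of an elimination. LiAlH4 reduces 4 to labd-13E-ene-7α,8α,15,19-tetraol F1. 2,2-Dimethoxypropane/PPTS gives the 7,8-acetonide F2. Ozonolysis (O3, then Me2S) cleaves C13=C14 to the methyl ketone F3. TBSCl/imidazole gives the 19-silyl ether F4. KHMDS/PhNTf2 at −78 °C gives the kinetic terminal enol triflate F5. Stille coupling with tributyl(vinyl)stannane (Pd(PPh3)4, LiCl, THF) gives the protected diene F6. Aqueous HF/MeCN removes silyl ether and acetonide in one operation to give 6.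

- **Step 8 (esterification).** The neopentyl C19-OH may react sluggishly, the activated Z-acid may isomerise to E, or some 7-O-acylation may occur. The fallback sets out from 6 and comes back at 13; the Z-alkene is built on the substrate instead of being carried in the acid. 6 is acylated with (diphenoxyphosphoryl)acetic acid (EDC, DMAP) to the 19-phosphonoacetate F7. An Ando olefination of F7 with aldehyde 7 (NaI, DBU, THF, 0 °C) then gives 13.

## Further compounds

F0 | step 2 | none | none
F1 | step 3 | labd-13E-ene-7α,8α,15,19-tetraol | OC/C=C(\C)CC[C@H]1[C@](C)(O)[C@H](O)C[C@H]2[C@@](C)(CO)CCC[C@@]21C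
F2 | step 3 | 7α,8α-O-isopropylidene-labd-13E-ene-15,19-diol | OC/C=C(\C)CC[C@H]1[C@]3(C)OC(C)(C)O[C@@H]3C[C@H]2[C@@](C)(CO)CCC[C@@]21C
F3 | step 3 | 19-hydroxy-7α,8α-isopropylidenedioxy-14,15-dinorlabdan-13-one | CC(=O)CC[C@H]1[C@]3(C)OC(C)(C)O[C@@H]3C[C@H]2[C@@](C)(CO)CCC[C@@]21C
F4 | step 3 | 19-(tert-butyldimethylsilyloxy)-7α,8α-isopropylidenedioxy-14,15-dinorlabdan-13-one | CC(=O)CC[C@H]1[C@]3(C)OC(C)(C)O[C@@H]3C[C@H]2[C@@](C)(CO[Si](C)(C)C(C)(C)C)CCC[C@@]21C
F5 | step 3 | 19-(tert-butyldimethylsilyloxy)-7α,8α-isopropylidenedioxy-14,15-dinorlabd-13(16)-en-13-yl trifluoromethanesulfonate | C=C(OS(=O)(=O)C(F)(F)F)CC[C@H]1[C@]3(C)OC(C)(C)O[C@@H]3C[C@H]2[C@@](C)(CO[Si](C)(C)C(C)(C)C)CCC[C@@]21C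
F6 | step 3 | 19-(tert-butyldimethylsilyloxy)-7α,8α-isopropylidenedioxylabda-13(16),14-diene | C=CC(=C)CC[C@H]1[C@]3(C)OC(C)(C)O[C@@H]3C[C@H]2[C@@](C)(CO[Si](C)(C)C(C)(C)C)CCC[C@@]21C
F7 | step 8 | 7α,8α-dihydroxylabda-13(16),14-dien-19-yl (diphenoxyphosphoryl)acetate | C=CC(=C)CC[C@H]1[C@](C)(O)[C@H](O)C[C@H]2[C@@](C)(COC(=O)CP(=O)(Oc3ccccc3)Oc3ccccc3)CCC[C@@]21C
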